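The disconnection on which everything rests is the C3′–C4′ bond of ring D (C1′–C5′, C10′), the gem-dimethyl cyclohexane of one decalin half: C4′, next to ring-fusion C5′, is a masked isopropenyl carbon. Ring C, with the C5′ and C10′ stereocentres, the C8′ methyl and C4′ itself, comes from (R)-carvone; rings A and B and the C11–C12 linker come from (+)-sclareolide. In the final step hydrogen-atom transfer converts the isopropenyl group into the tertiary C4′ radical, which nickel joins to the primary iodide at C3′. Two acceptor-type carbons are thus united reductively: ring D closes, quaternary C4′ is created, and the target forms directly from a ring-D-seco iodo-triene.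

Key step: step 9

Remark on numbering: each decalin half is numbered like a drimane (C4 gem-dimethyl carbon, C5 ring-fusion CH, C10 ring-fusion quaternary carbon, C8=C9 alkene, C11 and C12 the two linker CH2 groups). Unprimed numbers and rings A (C1–C5, C10) and B (C5–C10) belong to the sclareolide-derived half; primed numbers and rings C (C5′–C10′) and D (C1′–C5′, C10′) belong to the carvone-derived half. The target is C2-symmetric, (5S,10S,5′S,10′S), with both halves trans-fused.

Step 1
Reactants: 1 (R)-(−)-carvone
Product: 3 (5R,6S)-2,6-dimethyl-5-(prop-1-en-2-yl)cyclohex-2-en-1-one (6-methylcarvone; major trans epimer drawn), via lithium dienolate 2 (not isolated)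
Conditions: LiN(i-Pr)2, THF, −78 °C; MeI, −78 to 0 °C
Reagents that add atoms: iodomethane, CI
Why: Kinetic deprotonation at C6 gives the cross-conjugated lithium dienolate, which is C-methylated (enolate alkylation), and the configuration of the new C6 centre does not matter because it is flattened again in step 2.

Step 2
Reactants: 3 6-methylcarvone
Product: 5 (5S,6S)-2,6-dimethyl-6-(prop-2-en-1-yl)-5-(prop-1-en-2-yl)cyclohex-2-en-1-one, via lithium enolate 4 (not isolated)
Conditions: LiN(i-Pr)2, THF, −78 °C; allyl bromide, DMPU, −78 °C to rt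
Reagents that add atoms: allyl bromide, C=CCBr
Why: In this enolate alkylation allyl bromide should approach anti to the adjacent isopropenyl group, which sets the quaternary centre (future C10′) with the allyl arm trans to the isopropenyl arm, the relationship needed for the trans ring fusion.

Step 3
Reactants: 5 6-allyl-6-methylcarvone
Product: 7 (5S,6S)-2,6-dimethyl-6-(prop-2-en-1-yl)-5-(prop-1-en-2-yl)cyclohex-1-en-1-yl trifluoromethanesulfonate, via lithium enolate 6 (not isolated)
Conditions: LiBH(s-Bu)3, THF, −78 °C; PhNTf2, −78 °C to rt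
Reagents that add atoms: N-phenylbis(trifluoromethanesulfonimide), O=S(=O)(N(c1ccccc1)S(=O)(=O)C(F)(F)F)C(F)(F)F
Why: Conjugate hydride reduction of the beta-unsubstituted, carbonyl-hindered enone gives the regiodefined enolate, which is O-sulfonylated to the tetrasubstituted enol triflate without touching a stereocentre.

Step 4
Reactants: 8 (+)-sclareolide
Product: 9 methyl 2-[(4aS,8aS)-2,5,5,8a-tetramethyl-3,4,4a,5,6,7,8,8a-octahydronaphthalen-1-yl]acetate
Conditions: H2SO4 (conc.), MeOH, 65 °C
Reagents that add atoms: methanol, CO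
Why: Acid-catalysed lactone methanolysis with E1 loss of the C8 oxygen (Fischer esterification and dehydration) under equilibrating conditions should favour the tetrasubstituted C8=C9 alkene while leaving C5 and C10 untouched, and minor alkene isomers would be removed on AgNO3-impregnated silica.

Step 5
Reactants: 9 methyl ester
Product: 10 2-[(4aS,8aS)-2,5,5,8a-tetramethyl-3,4,4a,5,6,7,8,8a-octahydronaphthalen-1-yl]ethan-1-ol
Conditions: LiAlH4, THF, 0 °C to rt
Reagents that add atoms: none
Why: Hydride reduction of the ester gives the primary alcohol, and the isolated tetrasubstituted alkene is inert.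

Step 6
Reactants: 10 homoallylic alcohol
Product: 11 (4aS,8aS)-1-(2-iodoethyl)-2,5,5,8a-tetramethyl-3,4,4a,5,6,7,8,8a-octahydronaphthalene
Conditions: I2, PPh3, imidazole, CH2Cl2, 0 °C to rt
Reagents that add atoms: iodine, II
Why: Appel-type iodination of the primary alcohol proceeds through the alkoxyphosphonium ion and SN2 attack by iodide.

Step 7
Reactants: 11 primary iodide; 7 enol triflate
Product: 13 (4aS,8aS)-1-{2-[(5S,6S)-2,6-dimethyl-6-(prop-2-en-1-yl)-5-(prop-1-en-2-yl)cyclohex-1-en-1-yl]ethyl}-2,5,5,8a-tetramethyl-3,4,4a,5,6,7,8,8a-octahydronaphthalene, via alkylzinc iodide 12 (not isolated)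
Conditions: Zn dust (activated), LiCl, THF, 40 °C; then 7, Pd(OAc)2, SPhos, THF/NMP, 60 °C
Reagents that add atoms: none
Why: Zinc insertion into the C–I bond followed by Negishi sp3–sp2 cross-coupling forms the C12–C9′ bond, with a bulky electron-rich phosphine to drive the reaction at the hindered triflate, whose position fixes the C8′=C9′ alkene.

Step 8
Reactants: 13 tetraene
Product: 15 (4aS,8aS)-1-{2-[(5S,6S)-6-(3-iodopropyl)-2,6-dimethyl-5-(prop-1-en-2-yl)cyclohex-1-en-1-yl]ethyl}-2,5,5,8a-tetramethyl-3,4,4a,5,6,7,8,8a-octahydronaphthalene, via alkylzirconocene chloride 14 (not isolated)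
Conditions: Cp2Zr(H)Cl, THF, rt, dark; I2, 0 °C
Reagents that add atoms: iodine, II
Why: Hydrozirconation should place zirconium at the terminal carbon of the monosubstituted allyl alkene, which reacts much faster than the 1,1-disubstituted and tetrasubstituted alkenes, and iodinolysis of the C–Zr bond gives the primary iodide (hydrozirconation–iodination).

Step 9
Reactants: 15 ring-D-seco iodo-triene
Product: 16 1,2-bis[(4aS,8aS)-2,5,5,8a-tetramethyl-3,4,4a,5,6,7,8,8a-octahydronaphthalen-1-yl]ethane (CNP0372467.1)
Conditions: Mn(dpm)3 (cat., dpm = dipivaloylmethanate), Ni(acac)2 (cat.), PhSiH3 (slow addition), K2CO3, (CF3)2CHOH, ClCH2CH2Cl/propylene carbonate, rt, high dilution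
Reagents that add atoms: none
Why: Proposed new method: a manganese hydride formed from Mn(dpm)3 and PhSiH3 should transfer a hydrogen atom to the terminal CH2 of the C5′ isopropenyl group (Markovnikov) to give the tertiary C4′ radical, while low-valent nickel from Ni(acac)2 takes up the C3′–I bond, and radical capture followed by C(sp3)–C(sp3) reductive elimination from trivalent nickel joins C3′ to C4′. The closest known reaction is the intermolecular Mn/Ni dual-catalytic Markovnikov hydroalkylation of 1,1-disubstituted alkenes with primary alkyl iodides that forms quaternary carbons; what is new is its ring-closing use on an ω-iodoalkyl alkene. Ring D closes as a six-membered ring by formal 6-exo union of C4′ with C3′ through a seven-membered nickelacycle that contracts on reductive elimination. No new stereocentre is formed, because C4′ ends with two methyl groups (one is the former =CH2 plus the transferred hydrogen), and the trans ring fusion is already fixed by C5′ (S) and C10′ (S), whose two tether arms are trans-diequatorial on ring C and can only give the trans-decalin. The step needs hydrogen-atom transfer to the 1,1-disubstituted alkene rather than to the tetrasubstituted C8=C9 and C8′=C9′ alkenes, which their steric shielding should secure, and coupling rather than simple reduction of the radical or the iodide, which the intramolecular setting and slow silane addition should favour.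

Compound list
1 | (R)-(−)-carvone, (5R)-2-methyl-5-(prop-1-en-2-yl)cyclohex-2-en-1-one | CC1=CC[C@@H](C(C)=C)CC1=O | starting material
2 | lithium dienolate of 1 (O-lithium cross-conjugated C1–C6 enolate) | CC1=CC[C@@H](C(C)=C)C=C1O[Li] | intermediate
3 | (5R,6S)-2,6-dimethyl-5-(prop-1-en-2-yl)cyclohex-2-en-1-one (6-methylcarvone, major trans epimer drawn; C6 epimer mixture is used) | CC1=CC[C@@H](C(C)=C)[C@H](C)C1=O | intermediate
4 | lithium enolate of 3 (O-lithium C1–C6 enolate) | CC1=CC[C@@H](C(C)=C)C(C)=C1O[Li] | intermediate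
5 | (5S,6S)-2,6-dimethyl-6-(prop-2-en-1-yl)-5-(prop-1-en-2-yl)cyclohex-2-en-1-one (allyl trans to isopropenyl) | CC1=CC[C@@H](C(C)=C)[C@](C)(CC=C)C1=O | intermediate
6 | lithium enolate from conjugate reduction of 5 (O-lithium C1–C2 enolate) | CC1CC[C@@H](C(C)=C)[C@](C)(CC=C)C=1O[Li] | intermediate
7 | (5S,6S)-2,6-dimethyl-6-(prop-2-en-1-yl)-5-(prop-1-en-2-yl)cyclohex-1-en-1-yl trifluoromethanesulfonate | CC1CC[C@@H](C(C)=C)[C@](C)(CC=C)C=1OS(=O)(=O)C(F)(F)F | intermediate
8 | (+)-sclareolide, (3aR,5aS,9aS,9bR)-3a,6,6,9a-tetramethyldecahydronaphtho[2,1-b]furan-2(1H)-one | CC1(C)CCC[C@@]2(C)[C@H]1CC[C@@]1(C)OC(=O)C[C@@H]12 | starting material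
9 | methyl 2-[(4aS,8aS)-2,5,5,8a-tetramethyl-3,4,4a,5,6,7,8,8a-octahydronaphthalen-1-yl]acetate | COC(=O)CC1=C(C)CC[C@H]2C(C)(C)CCC[C@]12C | intermediate
10 | 2-[(4aS,8aS)-2,5,5,8a-tetramethyl-3,4,4a,5,6,7,8,8a-octahydronaphthalen-1-yl]ethan-1-ol | OCCC1=C(C)CC[C@H]2C(C)(C)CCC[C@]12C | intermediate
11 | (4aS,8aS)-1-(2-iodoethyl)-2,5,5,8a-tetramethyl-3,4,4a,5,6,7,8,8a-octahydronaphthalene | ICCC1=C(C)CC[C@H]2C(C)(C)CCC[C@]12C | intermediate
12 | alkylzinc iodide from 11 | I[Zn]CCC1=C(C)CC[C@H]2C(C)(C)CCC[C@]12C | intermediate
13 | (4aS,8aS)-1-{2-[(5S,6S)-2,6-dimethyl-6-(prop-2-en-1-yl)-5-(prop-1-en-2-yl)cyclohex-1-en-1-yl]ethyl}-2,5,5,8a-tetramethyl-3,4,4a,5,6,7,8,8a-octahydronaphthalene | CC1CC[C@@H](C(C)=C)[C@](C)(CC=C)C=1CCC2=C(C)CC[C@H]3C(C)(C)CCC[C@]23C | intermediate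
14 | alkylzirconocene chloride from 13 (Cp2Zr(Cl) at C3′) | CC1CC[C@@H](C(C)=C)[C@](C)(CCC[Zr](Cl)(C2C=CC=C2)C2C=CC=C2)C=1CCC3=C(C)CC[C@H]4C(C)(C)CCC[C@]34C | intermediate
15 | (4aS,8aS)-1-{2-[(5S,6S)-6-(3-iodopropyl)-2,6-dimethyl-5-(prop-1-en-2-yl)cyclohex-1-en-1-yl]ethyl}-2,5,5,8a-tetramethyl-3,4,4a,5,6,7,8,8a-octahydronaphthalene | CC1CC[C@@H](C(C)=C)[C@](C)(CCCI)C=1CCC2=C(C)CC[C@H]3C(C)(C)CCC[C@]23C | intermediate
16 | 1,2-bis[(4aS,8aS)-2,5,5,8a-tetramethyl-3,4,4a,5,6,7,8,8a-octahydronaphthalen-1-yl]ethane (CNP0372467.1) | CC1=C(CCC2=C(C)CC[C@H]3C(C)(C)CCC[C@]23C)[C@@]2(C)CCCC(C)(C)[C@@H]2CC1 | target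

Total step count: 9. Longest linear sequence: 6 steps (steps 1, 2, 3, 7, 8, 9 from carvone, or steps 4, 5, 6, 7, 8, 9 from sclareolide).

Steps most likely to fail

1. Step 9 (the proposed new method). The C4′ radical may be quenched by a second hydrogen-atom transfer, which amounts to hydrogenation of the isopropenyl group. The alkylnickel may also lose its iodide by β-hydride elimination or protonation before the two partners meet, and a free C3′ radical could close 7-endo onto the terminal CH2. The fallback uses known chemistry, sets out from 15 and comes back at 16. Kornblum oxidation (DMSO, NaHCO3, 100 °C) converts the primary iodide into the aldehyde F1. Fe(acac)3 and PhSiH3 in EtOH/ethylene glycol at 60 °C then generate the same C4′ radical, which adds 6-exo to the aldehyde carbon C3′ (hydrogen-atom-transfer radical cyclisation of an alkene onto a carbonyl group) to give the ring-D secondary alcohol F2, both C3′ epimers being usable. NaH, CS2 and MeI give the xanthate F3, and Bu3SnH/AIBN in toluene at 110 °C (Barton–McCombie deoxygenation) gives 16.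

2. Step 7. Oxidative addition and transmetalation at the tetrasubstituted enol triflate next to quaternary C10′ may be too slow, so that S–O cleavage of the triflate or decay of the zinc reagent takes over. The fallback sets out from 11 and 5, comes back at 13, and replaces steps 3 and 7 by carbonyl addition and reductive allylic transposition. Iodine–lithium exchange on 11 (t-BuLi, Et2O/pentane, −78 °C) gives the alkyllithium F4, which adds 1,2 to the hindered enone 5 (CeCl3 as additive if enolisation or 1,4-addition competes) to give the tertiary allylic alcohol F5. Ionisation with BF3·OEt2 in the presence of Et3SiH (CH2Cl2, −78 °C) forms the C7′–C8′–C9′ allyl cation, and hydride delivery to its less hindered C7′ end gives 13 with the tetrasubstituted C8′=C9′ alkene.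

3. Step 8. The zirconium hydride may not discriminate cleanly between the allyl and isopropenyl alkenes, and iodine may add to or isomerise the tetrasubstituted alkenes during the quench. The fallback sets out from 3, comes back at 15, and removes the late alkene discrimination altogether. Enolate 4 is alkylated with 1-chloro-3-iodopropane (DMPU, −78 °C to rt, attack again anti to the isopropenyl group) to give the chloropropyl enone F6. LiBH(s-Bu)3 and then PhNTf2 give, through the lithium enolate F7, the enol triflate F8. Coupling with 12 as in step 7 gives the chloride F9, whose C–Cl bond is inert to zinc and palladium, and NaI in butanone at reflux (Finkelstein exchange) gives 15.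

Further compounds
F1 | step 9 | 3-[(1S,6S)-1,3-dimethyl-6-(prop-1-en-2-yl)-2-{2-[(4aS,8aS)-2,5,5,8a-tetramethyl-3,4,4a,5,6,7,8,8a-octahydronaphthalen-1-yl]ethyl}cyclohex-2-en-1-yl]propanal (aldehyde at C3′) | CC1CC[C@@H](C(C)=C)[C@](C)(CCC=O)C=1CCC2=C(C)CC[C@H]3C(C)(C)CCC[C@]23C
F2 | step 9 | ring-D-closed secondary alcohol, 3′-hydroxy derivative of 16 (C3′ epimer mixture) | CC1CC[C@@H](C2(C)C)[C@](C)(CCC2O)C=1CCC3=C(C)CC[C@H]4C(C)(C)CCC[C@]34C
F3 | step 9 | O-alkyl S-methyl xanthate of F2 | CC1CC[C@@H](C2(C)C)[C@](C)(CCC2OC(=S)SC)C=1CCC3=C(C)CC[C@H]4C(C)(C)CCC[C@]34C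
F4 | step 7 | primary alkyllithium from 11 (not isolated) | [Li]CCC1=C(C)CC[C@H]2C(C)(C)CCC[C@]12C
F5 | step 7 | tertiary allylic alcohol from 1,2-addition of F4 to 5 (C9′ epimer mixture) | CC1=CC[C@@H](C(C)=C)[C@](C)(CC=C)C1(O)CCC2=C(C)CC[C@H]3C(C)(C)CCC[C@]23C
F6 | step 8 | (5S,6S)-6-(3-chloropropyl)-2,6-dimethyl-5-(prop-1-en-2-yl)cyclohex-2-en-1-one | CC1=CC[C@@H](C(C)=C)[C@](C)(CCCCl)C1=O
F7 | step 8 | lithium enolate from conjugate reduction of F6 (not isolated) | CC1CC[C@@H](C(C)=C)[C@](C)(CCCCl)C=1O[Li]
F8 | step 8 | (5S,6S)-6-(3-chloropropyl)-2,6-dimethyl-5-(prop-1-en-2-yl)cyclohex-1-en-1-yl trifluoromethanesulfonate | CC1CC[C@@H](C(C)=C)[C@](C)(CCCCl)C=1OS(=O)(=O)C(F)(F)F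
F9 | step 8 | chloro analogue of 15 (3-chloropropyl at C10′) | CC1CC[C@@H](C(C)=C)[C@](C)(CCCCl)C=1CCC2=C(C)CC[C@H]3C(C)(C)CCC[C@]23C
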